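In a one-step world starting material and reagent would give target and the target would stay. The midnight run instead reads 34.1% of target at 0.167 h but 9.1% at 5.00 h.

all flasks: reagent 0.0105 M
- midnight: starting material 0.0050 M; second substrate 2 mM; run made earlier
- spring: starting material 0.020 M; second substrate 2 mM; run made earlier
- flask: starting material 0.010 M; second substrate 2.00 mM; time 6.0 h

| run | time / h | target / % | starting material / % |
|---|---|---|---|
| midnight | 0.0500 | 18.8 | 79.6 |
| midnight | 0.167 | 34.1 | 56.7 |
| midnight | 0.500 | 33.4 | 41.4 |
| midnight | 1.50 | 21.3 | 26.3 |
| midnight | 5.00 | 9.1 | 11.2 |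
| spring | 0.0500 | 14.4 | 80.6 |
| spring | 0.167 | 18.3 | 58.1 |
| spring | 0.500 | 10.6 | 38.7 |
| spring | 1.50 | 4.0 | 22.0 |
| spring | 5.00 | 1.1 | 10.2 |

(standard deviation of a reading: 0.3 percentage points)

- the moment within 6.0 h at which there is most target
- the amount of target, in percent of the starting material charged, at that time

Count target as holding one reagent and each lost pair of starting material as holding one, leave second product out, and free reagent follows from the readings. First instants: by 0.0500 h the midnight run has lost 20.4% of its starting material and the spring run 19.4%. The ratio c(target)/(c(starting material)·c(reagent)) then reads 24.8 M⁻¹ in midnight and 25.1 M⁻¹ in spring.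

Middle: at 0.167 h the missing share is 9.20% in midnight and 23.6% in spring, and target shows its highest reading in midnight and in spring. The ratio gives 70.2 M⁻¹ and 70.3 M⁻¹. This is Q, the reaction quotient of the target-forming step at the height of the run.

Late: at 0.500 h it reads 98.4 M⁻¹ and 82.7 M⁻¹, while the missing share keeps growing.

At 0.167 h the two runs read nearly the same Q, with 0.0050 M and 0.020 M of starting material charged, but at 0.500 h their readings stand apart. The flask sits at the logarithmic midpoint of the two loadings, so my own reckoning takes the missing share there, 14.7%, keeps Q, and solves the balances: 28.0% of target, near 0.167 h.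

The forecast gives 28.5% (26% to 30.5%) at 0.22 h (0.16 h to 0.3 h), holding that “Mass-balance loss fits starting material + target → byproduct”.

The flask peaks at 0.200 h with 28.0% of target, and 18.0% side product stands beside it.

    second substrate + reagent ⇌ second product (K = 160 M⁻¹, k = 0.0420 M⁻¹ s⁻¹)
    target → over-reaction product (k = 5.40 × 10⁻⁷ s⁻¹)
    starting material + target → side product (k = 0.0880 M⁻¹ s⁻¹)
    starting material + reagent ⇌ target (K = 110 M⁻¹, k = 0.140 M⁻¹ s⁻¹)
    2 second substrate → self-condensation product (k = 0.140 M⁻¹ s⁻¹)

From the free amounts, Q in the flask at 6.00 h is 109 M⁻¹. The neighbour with 0.042 M of reagent reaches 65.0% of target, and at 6.00 h its Q is 111 M⁻¹.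

(The readings come from a simulation for substances that don't exist, noise included.)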